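**In the vessel.** Your flasks are closed, stirred and of constant volume. They hold substrate and catalyst, with gas held at its saturation value and none of it in solution at the start.

in all of them: gas 67 mM (held)
- south: substrate 2 M; catalyst 1.7 mol%; temperature 18 °C; run made earlier
- west: substrate 2 M; catalyst 2.6 mol%; temperature 34 °C; run made earlier
- winter: substrate 2.0 M; catalyst 1.2 mol%; at 10 °C until 80 s, from then on at 40 °C; time 2.0 min
- dawn: substrate 2.0 M; catalyst 1.2 mol%; temperature 10 °C; time 2.0 min
- noon: substrate 2.0 M; catalyst 1.2 mol%; temperature 25 °C; time 2.0 min
- spring: substrate 2.0 M; catalyst 1.2 mol%; temperature 40 °C; time 2.0 min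

south run (percent of the substrate charged)

| time / min | product / % |
|---|---|
| 0.200 | 3 |
| 0.333 | 4 |
| 0.500 | 12 |
| 0.833 | 15 |
| 1.33 | 24 |
| 2.50 | 50 |

west run (percent of the substrate charged)

| time / s | product / % |
|---|---|
| 10.0 | 3 |
| 15.0 | 7 |
| 25.0 | 7 |
| 40.0 | 18 |
| 50.0 | 18 |

(standard deviation of a reading: 1.5 percentage points)

- at the start none of the gas is in solution

1. the flask with the highest amount of product, in percent of the substrate charged ("all alike" if they lie within 1.5 percentage points) (winter / dawn / noon / spring / all alike)
2. final product, as a percentage of the substrate charged, in winter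
3. final product, as a percentage of the substrate charged, in dawn
4. final product, as a percentage of the substrate charged, in noon
5. final product, as a percentage of the substrate charged, in spring

**What you inherit.** South reached 50.0 % of the charge in 2.50 min, a slope of 0.200 min⁻¹. West, with more catalyst and more heat, reached 18.0 % in 50.0 s, or 0.216 min⁻¹, hardly different. So I take the west slope as the feed ceiling, the fraction of the charge per minute that I reckon the arriving gas can turn into product. A flask running at it has gas transfer as its rate-limiting step. It is a reading, and each point carries 1.5 percentage points of scatter.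

**When you come.** By my reckoning, 2.0 min at the ceiling gives 43.2 % of the charge as product, so expect more substrate than product. Dawn is leaner and colder than either run, so I expect it to fall short, by an amount I do not reckon. Spring is hotter, so I put it above dawn, and winter between them. Leave the stirring and the gas alone: the ceiling was read with them as they stand.

**The forecast.** It differs from mine. It calls the flasks all alike, with winter 40.0 %, dawn 39.5 %, noon 40.5 % and spring 41.0 %, holding that “the simplest reading is gas-transfer limitation”.

**The result.** The highest is spring: winter 35.8 %, dawn 30.8 %, noon 39.2 %, spring 43.8 %. Spring stands close to the ceiling, and dawn lies 12 points under it.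

    substrate + partner + catalyst → product + catalyst, rate k1*[substrate]*[partner]*[catalyst]/(1 + ([substrate]/sat1)) (0.0991 M, k = 240 M⁻² s⁻¹, Ea = 41.0 kJ mol⁻¹)
    2 substrate → homo dimer (k = 7.18 × 10⁻⁶ M⁻¹ s⁻¹, Ea = 74.0 kJ mol⁻¹)
    gas ⇌ partner, rate k3*(csat - [partner]) (kL = 0.121 s⁻¹)
    (constants at 25 °C)

**The neighbour.** Charge dawn with 3 mol% of catalyst instead of 1.2 mol%, all else held. The ceiling stays 43.2 %, as its reckoning holds no catalyst. This neighbour of dawn gives 39.5 %, more than dawn. The ceiling stands higher still. The gap of this neighbour is 3.7 points, with 60.5 % of the charge still substrate.

All runs are calculated on assumed constants.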